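**Strategy**

Ring A of the target (C7′–O–C9–C8–C8′) is an ArCH–O–CH2 unit spanning the C8–C8′ bond, and C8 bears an acyloxy group; the key step exploits exactly this by cutting ring A back to a carbonyl ylide and an enol-acetate alkene. One [3+2] cycloaddition of ArCH=O(+)–CH2(−) to the C8=C8′ bond of an (R)-5-aryl-4-acetoxybutenolide (ring B as lactone, C9′ as carbonyl) should form C9–C8 and C7′–C8′, close ring A and set C8, C8′ and C7′ from the C7 stereocentre alone. The ylide comes from a racemic α-silylbenzyl chloromethyl ether and fluoride. Lactone-to-ether reduction, acetylation and debenzylation then give the target.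

Key step: step 10

Remarks on the chemistry (one line each):
- Lignan numbering is used: C7/C7′ carry the aryl groups, C8 is the acetoxy bridgehead, C8′ the CH bridgehead, C9/C9′ the OCH2 carbons; ring A = C7′–O–C9–C8–C8′, ring B = C7–O–C9′–C8′–C8; Ar = 4-benzyloxy-3-methoxyphenyl.
- Assumption (step 2): the (R)-acid/(R)-amine pair is taken as the less soluble salt; if the opposite pair crystallises, (S)-1-phenylethylamine is used and nothing else changes.
- The silyl group of the ylide precursor is dimethylphenylsilyl, because it can be placed on the aldehyde carbon by copper catalysis without a free lithium alkoxide (no Brook rearrangement); it leaves as the fluorosilane in step 10.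
- The tetronate oxygen is carried as a 4-methoxybenzyl group, because the ketene-ylide reaction gives a 4-alkoxybutenolide and this group comes off with mild acid while the phenolic benzyl ether stays.

**Route**

Step 1
Reactants: 1 vanillylmandelic acid (racemic)
Product: 2 racemic 2-[4-(benzyloxy)-3-methoxyphenyl]-2-hydroxyacetic acid
Conditions: BnBr (1.1 equiv), NaOH (3 equiv), EtOH/H2O, 60 °C, N2; then aq. HCl to pH 2
Reagents that add atoms: benzyl bromide, BrCc1ccccc1
Why: Williamson etherification, in which the phenoxide is the only strongly nucleophilic oxygen in aqueous alkali and any benzyl ester formed is saponified in the same pot, so only the phenol should end up benzylated (racemate, no stereocentre set).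

Step 2
Reactants: 2 racemic 2-[4-(benzyloxy)-3-methoxyphenyl]-2-hydroxyacetic acid
Product: 3 (R)-1-phenylethylammonium (R)-2-[4-(benzyloxy)-3-methoxyphenyl]-2-hydroxyacetate
Conditions: (R)-1-phenylethylamine (1.0 equiv), EtOH, 70 °C to 5 °C; recrystallisation from EtOH to constant rotation
Reagents that add atoms: (R)-1-phenylethylamine, C[C@@H](N)c1ccccc1
Why: Classical resolution by diastereomeric salt crystallisation, the standard access to single enantiomers of mandelic acids; the (R) configuration of the future C7 is selected here, not created, and is to be checked by chiral HPLC.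

Step 3
Reactants: 3 (R)-1-phenylethylammonium (R)-2-[4-(benzyloxy)-3-methoxyphenyl]-2-hydroxyacetate
Product: 5 4-methoxybenzyl (R)-2-[4-(benzyloxy)-3-methoxyphenyl]-2-hydroxyacetate, via free (R)-acid 4 (not isolated)
Conditions: 1 M HCl/EtOAc partition, solvent switch to DMF; 4-methoxybenzyl chloride (1.1 equiv), KHCO3 (1.5 equiv), NaI (5 mol%), DMF, rt
Reagents that add atoms: 4-methoxybenzyl chloride, COc1ccc(CCl)cc1
Why: Acidification frees the acid and SN2 O-alkylation of its carboxylate under bicarbonate should give the ester without touching the secondary hydroxyl or the C7–H, so the configuration is retained.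

Step 4
Reactants: 5 4-methoxybenzyl (R)-2-[4-(benzyloxy)-3-methoxyphenyl]-2-hydroxyacetate
Product: 7 (R)-5-[4-(benzyloxy)-3-methoxyphenyl]-4-[(4-methoxybenzyl)oxy]furan-2(5H)-one, via ester phosphorane 6 (not isolated)
Conditions: Ph3P=C=C=O (1.1 equiv), THF, 65 °C
Reagents that add atoms: (triphenylphosphoranylidene)ketene, O=C=C=P(c1ccccc1)(c1ccccc1)c1ccccc1
Why: Domino addition–intramolecular Wittig olefination, in which the hydroxyl adds across the C=C of the cumulated ylide and the resulting ester phosphorane olefinates the neighbouring ester carbonyl to the 4-alkoxybutenolide under neutral conditions, so C7 should stay (R).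

Step 5
Reactants: 7 (R)-5-[4-(benzyloxy)-3-methoxyphenyl]-4-[(4-methoxybenzyl)oxy]furan-2(5H)-one
Product: 8 (R)-5-[4-(benzyloxy)-3-methoxyphenyl]-4-hydroxyfuran-2(5H)-one (5-aryl tetronic acid)
Conditions: TFA/CH2Cl2 (1:9), anisole (10 equiv), 0 °C, 30 min
Reagents that add atoms: none
Why: Acidolysis of a 4-methoxybenzyl vinylogous ester (SN1 loss of the 4-methoxybenzyl cation, trapped by anisole in a Friedel–Crafts alkylation) should free the tetronic acid, while the phenolic benzyl ether gives no comparably stabilised cation and stays on.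

Step 6
Reactants: 8 (R)-5-[4-(benzyloxy)-3-methoxyphenyl]-4-hydroxyfuran-2(5H)-one
Product: 9 (R)-4-acetoxy-5-[4-(benzyloxy)-3-methoxyphenyl]furan-2(5H)-one
Conditions: isopropenyl acetate (5 equiv), TsOH·H2O (2 mol%), CH2Cl2, 40 °C
Reagents that add atoms: isopropenyl acetate, CC(=C)OC(C)=O
Why: Acid-catalysed acyl transfer from isopropenyl acetate to the acidic enol (O-acetylation) should give the enol acetate without any base, which avoids both removal of the acidic C7–H and O-to-C acyl migration.

Step 7
Reactants: 10 4-(benzyloxy)-3-methoxybenzaldehyde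
Product: 11 racemic [4-(benzyloxy)-3-methoxyphenyl][dimethyl(phenyl)silyl]methanol
Conditions: PhMe2Si–Bpin (1.2 equiv), CuCl (5 mol%), 1,3-bis(2,6-diisopropylphenyl)imidazolium chloride (5 mol%), NaOtBu (12 mol%), MeOH (2 equiv), THF, 0 °C to rt
Reagents that add atoms: (dimethylphenylsilyl)boronic acid pinacol ester, C[Si](C)(c1ccccc1)B1OC(C)(C)C(C)(C)O1
Why: Copper-catalysed 1,2-addition of a silyl nucleophile from the Si–B reagent to the aldehyde, with protonation by methanol, should give the α-hydroxysilane without the free lithium alkoxide that would undergo Brook rearrangement; the new stereocentre is racemic and is erased in step 10.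

Step 8
Reactants: 11 racemic [4-(benzyloxy)-3-methoxyphenyl][dimethyl(phenyl)silyl]methanol
Product: 12 racemic {[4-(benzyloxy)-3-methoxyphenyl][(methylsulfanyl)methoxy]methyl}dimethyl(phenyl)silane
Conditions: Me2S (8 equiv), dibenzoyl peroxide (4 equiv), MeCN, 0 °C
Reagents that add atoms: dimethyl sulfide, CSC
Why: Pummerer-type methylthiomethylation, in which dimethyl sulfide and the peroxide give a methylene(methyl)sulfonium ion that the alcohol captures, runs without base or strong acid, so neither Brook rearrangement nor benzylic ionisation of the α-silyl alcohol should occur.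

Step 9
Reactants: 12 racemic {[4-(benzyloxy)-3-methoxyphenyl][(methylsulfanyl)methoxy]methyl}dimethyl(phenyl)silane
Product: 13 racemic {[4-(benzyloxy)-3-methoxyphenyl](chloromethoxy)methyl}dimethyl(phenyl)silane
Conditions: SO2Cl2 (1.0 equiv), cyclohexene (2 equiv), CH2Cl2, −78 °C to 0 °C; evaporate and use crude
Reagents that add atoms: sulfuryl chloride, ClS(Cl)(=O)=O
Why: Chlorinolysis of the O,S-acetal (S-chlorination, loss of methanesulfenyl chloride, collapse of the oxocarbenium chloride ion pair) should give the chloromethyl ether without the strong acid that would ionise the electron-rich α-silylbenzyl C–O bond; cyclohexene traps the sulfenyl chloride.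

Step 10
Reactants: 9 (R)-4-acetoxy-5-[4-(benzyloxy)-3-methoxyphenyl]furan-2(5H)-one, 13 racemic {[4-(benzyloxy)-3-methoxyphenyl](chloromethoxy)methyl}dimethyl(phenyl)silane
Product: 15 9′-oxo-1-acetoxypinoresinol dibenzyl ether (7R,7′S,8S,8′R; ring B as lactone), via carbonyl ylide 14 (not isolated)
Conditions: 13 (2.5 equiv, added over 2 h), CsF (4 equiv, flame-dried), MeCN, rt
Reagents that add atoms: none
Why: Proposed new method: ionisation of the C–Cl bond of 13 and fluoride attack at silicon (a 1,3-elimination) release the non-stabilised carbonyl ylide 14, which adds suprafacially and in one concerted step across the electron-poor C8=C8′ bond of 9; the closest known reaction is the fluoride-induced [3+2] cycloaddition of carbonyl ylides from α-silyl α′-chloro ethers to acrylates, fumarates and maleates, not yet shown for a β-acyloxy butenolide or for an ylide carrying silicon on the benzylic carbon. Ring A is closed by this intermolecular 1,3-dipolar cycloaddition, with C9–C8 and C7′–C8′ formed together, so the A/B fusion is necessarily cis. C8 and C8′ are controlled by the C7 aryl group of 9, which shields one face of the nearly planar butenolide so that the dipole adds anti to it, and C7′ is controlled by an exo transition state in which the ylide aryl group points away from the lactone carbonyl. The regiochemistry needed (CH2 end to C8, ArCH end to C8′) rests on pairing the larger HOMO coefficient of the unsubstituted ylide carbon with the β-carbon C8 of the enoate, and on sterics, since the small CH2 end goes to the fully substituted C8. Compared with a 4-alkoxybutenolide, the 4-acetoxy group makes the double bond a better acceptor and puts the C8 oxygen in place, and sparingly soluble CsF keeps the medium near neutral so that the acidic C7–H of 9 is not removed.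

Step 11
Reactants: 15 9′-oxo-1-acetoxypinoresinol dibenzyl ether
Product: 16 9′-hydroxy-1-hydroxypinoresinol dibenzyl ether (C9′ lactol, both anomers, free C8 hydroxyl)
Conditions: iBu2AlH (4 equiv), CH2Cl2, −78 °C; MeOH at −78 °C, then aq. KNaC4H4O6 (potassium sodium tartrate)
Reagents that add atoms: none
Why: Hydride reduction of a γ-lactone with iBu2AlH stops at the aluminium hemiacetal at −78 °C and should give the lactol on work-up, the acetate being cleaved the same way (any that survives converges on 18 after steps 12 and 13); only the inconsequential anomeric centre C9′ is new.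

Step 12
Reactants: 16 9′-hydroxy-1-hydroxypinoresinol dibenzyl ether
Product: 17 1-hydroxypinoresinol dibenzyl ether (7R,7′S,8S,8′R)
Conditions: Et3SiH (5 equiv), BF3·OEt2 (2 equiv), CH2Cl2, −78 °C
Reagents that add atoms: none
Why: Ionic hydrogenation (Lewis-acid ionisation of the lactol to the cyclic oxocarbenium ion, then hydride transfer from the silane) should turn C9′ into CH2, and at −78 °C the tertiary C8 hydroxyl and the two benzylic ring ethers should not ionise, so C7, C7′, C8 and C8′ stay as set.

Step 13
Reactants: 17 1-hydroxypinoresinol dibenzyl ether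
Product: 18 1-acetoxypinoresinol dibenzyl ether
Conditions: Ac2O (5 equiv), Et3N (6 equiv), DMAP (0.5 equiv), CH2Cl2, rt to 40 °C
Reagents that add atoms: acetic anhydride, CC(=O)OC(C)=O
Why: DMAP-catalysed acylation (Steglich-type nucleophilic catalysis through the N-acetylpyridinium ion) is the standard way to acetylate a hindered tertiary alcohol, and the C8 hydroxyl is the only free hydroxyl in 17.

Step 14
Reactants: 18 1-acetoxypinoresinol dibenzyl ether
Product: 19 1-acetoxypinoresinol
Conditions: H2 (1 atm), Pd/C (10% palladium on carbon), EtOAc, rt, stopped at full debenzylation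
Reagents that add atoms: none
Why: Catalytic hydrogenolysis under neutral conditions cleaves the two aryl benzyl ethers much faster than the dialkyl benzylic C7–O and C7′–O bonds of the furofuran and leaves the acetate alone, so it should give the target with all four stereocentres unchanged.

**Compound list**

1 | vanillylmandelic acid, racemic [2-hydroxy-2-(4-hydroxy-3-methoxyphenyl)acetic acid] | COc1cc(C(O)C(=O)O)ccc1O | starting material
2 | racemic 2-[4-(benzyloxy)-3-methoxyphenyl]-2-hydroxyacetic acid | COc1cc(C(O)C(=O)O)ccc1OCc1ccccc1 | intermediate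
3 | (R)-1-phenylethylammonium (R)-2-[4-(benzyloxy)-3-methoxyphenyl]-2-hydroxyacetate | [O-]C(=O)[C@H](O)c1ccc(OCc2ccccc2)c(OC)c1.C[C@@H]([NH3+])c1ccccc1 | intermediate
4 | (R)-2-[4-(benzyloxy)-3-methoxyphenyl]-2-hydroxyacetic acid (not isolated) | O[C@@H](C(=O)O)c1ccc(OCc2ccccc2)c(OC)c1 | intermediate
5 | 4-methoxybenzyl (R)-2-[4-(benzyloxy)-3-methoxyphenyl]-2-hydroxyacetate | O[C@@H](C(=O)OCc1ccc(OC)cc1)c1ccc(OCc2ccccc2)c(OC)c1 | intermediate
6 | 4-methoxybenzyl (R)-2-[4-(benzyloxy)-3-methoxyphenyl]-2-[(triphenylphosphoranylidene)acetoxy]acetate (ester phosphorane, not isolated) | O=C(C=P(c1ccccc1)(c1ccccc1)c1ccccc1)O[C@@H](C(=O)OCc1ccc(OC)cc1)c1ccc(OCc2ccccc2)c(OC)c1 | intermediate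
7 | (R)-5-[4-(benzyloxy)-3-methoxyphenyl]-4-[(4-methoxybenzyl)oxy]furan-2(5H)-one | COc1ccc(COC2=CC(=O)O[C@@H]2c2ccc(OCc3ccccc3)c(OC)c2)cc1 | intermediate
8 | (R)-5-[4-(benzyloxy)-3-methoxyphenyl]-4-hydroxyfuran-2(5H)-one | OC1=CC(=O)O[C@@H]1c1ccc(OCc2ccccc2)c(OC)c1 | intermediate
9 | (R)-4-acetoxy-5-[4-(benzyloxy)-3-methoxyphenyl]furan-2(5H)-one (C8=C8′ dipolarophile; C7 = C5 of the ring) | CC(=O)OC1=CC(=O)O[C@@H]1c1ccc(OCc2ccccc2)c(OC)c1 | intermediate
10 | 4-(benzyloxy)-3-methoxybenzaldehyde | COc1cc(C=O)ccc1OCc1ccccc1 | starting material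
11 | racemic [4-(benzyloxy)-3-methoxyphenyl][dimethyl(phenyl)silyl]methanol | COc1cc(C(O)[Si](C)(C)c2ccccc2)ccc1OCc1ccccc1 | intermediate
12 | racemic {[4-(benzyloxy)-3-methoxyphenyl][(methylsulfanyl)methoxy]methyl}dimethyl(phenyl)silane | COc1cc(C(OCSC)[Si](C)(C)c2ccccc2)ccc1OCc1ccccc1 | intermediate
13 | racemic {[4-(benzyloxy)-3-methoxyphenyl](chloromethoxy)methyl}dimethyl(phenyl)silane (chloromethyl α-silylbenzyl ether) | COc1cc(C(OCCl)[Si](C)(C)c2ccccc2)ccc1OCc1ccccc1 | intermediate
14 | carbonyl ylide ArCH=O(+)–CH2(−) (not isolated) | COc1cc(C=[O+][CH2-])ccc1OCc1ccccc1 | intermediate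
15 | 9′-oxo-1-acetoxypinoresinol dibenzyl ether: cis-fused bicycle, ring A tetrahydrofuran, ring B γ-lactone (C9′=O), both aryl groups exo, C8–OAc and C8′–H cis; (7R,7′S,8S,8′R) | COc1cc([C@H]2OC[C@]3(OC(C)=O)[C@@H](c4ccc(OCc5ccccc5)c(OC)c4)OC(=O)[C@H]23)ccc1OCc1ccccc1 | intermediate
16 | 9′-hydroxy-1-hydroxypinoresinol dibenzyl ether (C9′ lactol, anomeric mixture; free C8–OH) | COc1cc([C@H]2OC[C@]3(O)[C@@H](c4ccc(OCc5ccccc5)c(OC)c4)OC(O)[C@H]23)ccc1OCc1ccccc1 | intermediate
17 | 1-hydroxypinoresinol dibenzyl ether (7R,7′S,8S,8′R) | COc1cc([C@H]2OC[C@]3(O)[C@@H](c4ccc(OCc5ccccc5)c(OC)c4)OC[C@H]23)ccc1OCc1ccccc1 | intermediate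
18 | 1-acetoxypinoresinol dibenzyl ether (7R,7′S,8S,8′R) | COc1cc([C@H]2OC[C@]3(OC(C)=O)[C@@H](c4ccc(OCc5ccccc5)c(OC)c4)OC[C@H]23)ccc1OCc1ccccc1 | intermediate
19 | 1-acetoxypinoresinol (7R,7′S,8S,8′R) | COc1cc([C@H]2OC[C@]3(OC(C)=O)[C@@H](c4ccc(O)c(OC)c4)OC[C@H]23)ccc1O | target

**Step count**

Total: 14 steps. Longest linear sequence: 11 steps (1–6, then 10–14); the ylide arm (7–9) is three steps.

**Steps most likely to fail**

1. Step 10 (labelled as a new method). What may go wrong: fluoride strips the enol acetate or removes the C7–H of 9 before the ylide is trapped (loss of the dipolarophile or of enantiopurity); the ylide adds with reversed regiochemistry or without face and exo control; or the ylide collapses faster than it adds.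
Fallback (known chemistry; sets out from aldehyde 10, returns at 17, then steps 13 and 14 as written): vinylmagnesium bromide in THF at 0 °C should give the racemic allylic alcohol F1. Sharpless kinetic resolution–epoxidation [Ti(OiPr)4, D-(−)-diisopropyl tartrate, tBuOOH, 4 Å molecular sieves, CH2Cl2, −20 °C, about half conversion] should convert its (S)-enantiomer into the erythro epoxy alcohol F2, which fixes C7′. NaH and propargyl bromide in THF should give the propargyl ether F3. Sonogashira coupling with 1-(benzyloxy)-4-iodo-2-methoxybenzene [Pd(PPh3)2Cl2, CuI, Et3N] should give the aryl alkyne F4. Cp2TiCl (trivalent titanium, from Cp2TiCl2 and Zn in THF) should open the epoxide to the C8′ radical, which cyclises 5-exo-dig to the trans-2-aryl-4-arylidene-tetrahydrofuran-3-methanol F5. OsO4 with N-methylmorpholine N-oxide should dihydroxylate the exocyclic alkene anti to the neighbouring CH2OH to give the triol F6, which fixes C8; both C7 epimers serve. Camphorsulfonic acid in CH2Cl2 should then ionise the benzylic C7 hydroxyl so that the C9′ hydroxyl closes ring B, giving 17.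

2. Step 9. What may go wrong: competing chlorination of the electron-rich arene, or ionisation and hydrolysis of the chloromethyl ether during concentration and transfer, so that little intact ylide precursor reaches step 10.
Fallback (sets out from aldehyde 10, returns at cycloadduct 15; replaces steps 7–9): the same ylide is generated from the regioisomeric precursor that carries chlorine on the benzylic carbon and silicon on the methylene, the precursor type for which fluoride-induced ylide formation is established. Acetalisation of 10 with (trimethylsilyl)methanol (2.2 equiv, pyridinium p-toluenesulfonate, benzene, azeotropic removal of water) should give the bis[(trimethylsilyl)methyl] acetal F7. Acetyl chloride in CH2Cl2 at 0 °C should convert it into the α-chlorobenzyl (trimethylsilyl)methyl ether F8. Used at once with 9 and CsF in MeCN, F8 should release ylide 14 and give 15.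

3. Step 12. What may go wrong: the Lewis acid ionises the benzylic C7–O or C7′–O bond, which scrambles C7 or C7′ or leads to reductive opening of a ring.
Fallback (sets out from 15, returns at 17; replaces steps 11 and 12): LiAlH4 in THF at 0 °C should reduce the lactone and cleave the acetate to give the triol F9. MsCl (1.1 equiv) in pyridine at 0 °C should sulfonylate only the primary C9′ hydroxyl to give the primary mesylate F10. On warming, the C7 hydroxyl displaces the mesylate (5-exo-tet Williamson closure of ring B, C7 untouched) to give 17 without any Lewis acid.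

**Further compounds**

F1 | step 10 | racemic 1-[4-(benzyloxy)-3-methoxyphenyl]prop-2-en-1-ol | COc1cc(C(O)C=C)ccc1OCc1ccccc1
F2 | step 10 | erythro epoxy alcohol, (S)-configured carbinol geometry at the future C7′: [4-(benzyloxy)-3-methoxyphenyl](oxiran-2-yl)methanol | COc1cc([C@@H](O)[C@H]2CO2)ccc1OCc1ccccc1
F3 | step 10 | propargyl ether of F2 | COc1cc([C@@H](OCC#C)[C@H]2CO2)ccc1OCc1ccccc1
F4 | step 10 | aryl alkyne: 3-[4-(benzyloxy)-3-methoxyphenyl]prop-2-ynyl ether of F2 | COc1cc([C@@H](OCC#Cc2ccc(OCc3ccccc3)c(OC)c2)[C@H]2CO2)ccc1OCc1ccccc1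
F5 | step 10 | trans-2-aryl-4-arylidene-tetrahydrofuran-3-methanol (ring A with C8=C7 exocyclic, alkene geometry not controlling) | COc1cc([C@H]2OCC(=Cc3ccc(OCc4ccccc4)c(OC)c3)[C@@H]2CO)ccc1OCc1ccccc1
F6 | step 10 | triol: ring A with C8–OH, C7 carbinol (both epimers) and C9′ CH2OH | COc1cc([C@H]2OC[C@](O)(C(O)c3ccc(OCc4ccccc4)c(OC)c3)[C@@H]2CO)ccc1OCc1ccccc1
F7 | step 9 | 4-(benzyloxy)-3-methoxybenzaldehyde bis[(trimethylsilyl)methyl] acetal | COc1cc(C(OC[Si](C)(C)C)OC[Si](C)(C)C)ccc1OCc1ccccc1
F8 | step 9 | racemic α-chloro-4-(benzyloxy)-3-methoxybenzyl (trimethylsilyl)methyl ether | COc1cc(C(Cl)OC[Si](C)(C)C)ccc1OCc1ccccc1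
F9 | step 12 | triol from reduction of 15 (C7 defined, R) | COc1cc([C@H]2OC[C@](O)([C@H](O)c3ccc(OCc4ccccc4)c(OC)c3)[C@@H]2CO)ccc1OCc1ccccc1
F10 | step 12 | primary C9′ mesylate of F9 | COc1cc([C@H]2OC[C@](O)([C@H](O)c3ccc(OCc4ccccc4)c(OC)c3)[C@@H]2COS(C)(=O)=O)ccc1OCc1ccccc1
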